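## The problem

The target is a C40 carotenoid in which two six-membered rings that share no atoms are held apart by an eighteen-carbon chain (C7 to C7') carrying seven E double bonds, four methyl branches and one triple bond (C7'≡C8'), so the synthesis is mainly a matter of building a long polyene with full control of geometry and joining two different ends. Ring B (C1'–C6', a cyclohexene) has one stereocentre, C3' (R), with nothing nearby to induce it, whereas the saturated ring A (C1–C6) has three, C3 (S), C5 (S) and C6 (S), with the C3 and C5 hydroxyls cis and the tertiary C6 hydroxyl trans to both. C3 and C3' have the same spatial sense as C4 of (4R,6R)-actinol, so one chiral-pool ketone can serve both rings. In ring A the C3 oxygen can bias an epoxidation of C5=C6, and the oxirane can pass its configuration to C5 by inversion while C6 keeps its oxygen. The polyene is sensitive to light, oxygen and acid, and the tertiary allylic C6–OH ionises in acid once C7=C8 is in place. Terminal diynes and polyenyl bromides are short-lived, and the 9'E enyne drifts towards 9'Z under equilibrating conditions, so only the central C15=C15' bond may be left to equilibration. The feature that opens the key step is that C9' carries a methyl group trans to H-10' on an alkene conjugated with C7'≡C8'. This is the imprint of syn addition of methyl and a metal across the terminal alkyne of a ring-bound buta-1,3-diyne, with the metal at C10' marking where C11'–C15' is attached.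

## Retrosynthesis

**Target 36 to the two C20 halves.** Removal of the two silyl ethers leads to 35, which is cut at the central C15=C15' bond into the ring B phosphonium salt 18 and the ring A aldehyde 32. This is the only chain double bond that is disubstituted, unbranched and safely corrected by mild heating, and the cut divides the molecule into two halves of equal size. The phosphonium function is placed on the ring B half because the tertiary allylic C6–OH of ring A would not survive bromide and phosphonium formation. The forward Wittig reaction has only to tolerate two free tertiary hydroxyls.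

**Salt 18 to ester 15.** The salt comes from alcohol 16 (through bromide 17) and 16 from ester 15 by reduction. No skeletal bond is involved.

**Ester 15 to diyne 9, iodide 11 and AlMe3 (12).** The C9'–CH3 and C10'–C11' bonds are cut together. The neighbouring cuts (C11'=C12' by olefination of a C15 enynal, or C8'–C9' by coupling a preformed enynol) rely on a purchased double-bond geometry and need extra redox steps. The chosen cut installs the methyl branch, the 9'E alkene and the C10'–C11' bond in one flask, and precursor 9 has no stereogenic double bond at all. The forward reaction must attack only the terminal alkyne, place methyl on C9', and couple with retention.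

**Diyne 9 to triflate 4 and diyne 5.** The C6'–C7' bond is cut, leading through silyl diyne 8 to enol triflate 4 and the monolithiated form (6, as zinc reagent 7) of bis-silyl diyne 5. Triflate 4 comes from silyl ether 2 (through enolate 3) and 2 from actinol 1. The C6 stereocentre of actinol is erased on purpose and C4 is kept.

**Iodide 11 to aldehyde ester 10.** One C=C bond is cut by a Takai iodoolefination. The trisubstituted alkene is bought with its E geometry.

**Aldehyde 32 to aldehyde 28 and then to aldehyde 23.** 32 comes from ester 30 through alcohol 31, and 30 is cut at C11=C12 into C15 aldehyde 28 and phosphonate 24 (used as its sodium salt 29). 28 comes through alcohol 27 from ester 26, which is cut at C7=C8 into the ring aldehyde 23 and again 24 (used there as its lithium salt 25). Using the same five-carbon reagent twice keeps the number of building blocks small, and it brings the C9 and C13 alkenes with their geometry already set.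

**Aldehyde 23 to triflate 4.** 23 is the oxidation product of triol 22, whose C5–O bond is cut back to the anti epoxy alcohol 21 (water at C5 with inversion, C6 keeps the oxirane oxygen). This stage is chosen because C6 is not yet allylic, so C6 ionisation cannot compete. 21 comes from allylic alcohol 20 by reagent-controlled epoxidation, 20 from ester 19, and 19 from triflate 4 by carbonylation. Triflate 4 is thus the branch point for both rings.

## Roads not taken

Alternative 1: The cut is inside ring A (C2–C3 and C1–C6), a [4+2] assembly of the carbocycle from the pyrone A1 (3-hydroxy-4-methyl-2-pyrone) and the enal A2 (methacrolein). In the forward step an amine turns A1 into its dienolate, which adds across A2 to give the bridged lactone A3 (a 2-oxabicyclo[2.2.2]octenone).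
- Merits: one step builds ring A from two simple achiral pieces; the bridgehead C6 already has its hydroxyl; the lactone bridge fixes O-3 and C7 cis on the ring, which is the relationship the target needs; a C4=C5 alkene remains for the C5 hydroxyl; a chiral amine could make it enantioselective.
- Weak points: absolute configuration rests on catalyst control; the formyl group on C1 has to be deoxygenated to the second methyl; the tertiary C5–OH must be added to C4=C5 with the right regiochemistry and on the face of the lactone bridge; the lactone must be opened and C7 adjusted; the enyne half is not addressed.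
- Comparison: for ring A it needs fewer ring-forming operations and avoids an epoxide opening, which is a real advantage. The chosen plan sets against this a single chiral-pool ketone that supplies C3 and C3' of both rings, and a reagent-controlled epoxidation followed by a stereospecific opening for C5 and C6.

Alternative 2: The cut is the C5–O bond. In the forward step the tert-butyl carbonate on O-3 of the anti epoxy enone A4 is activated by a boron Lewis acid; its carbonyl oxygen attacks C5 from the face opposite the oxirane, the tert-butyl group is lost, and the 3,5-cyclic carbonate A5 results with the oxirane oxygen left on C6.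
- Merits: intramolecular delivery secures both the site (C5) and the 3,5-cis relationship; the enone deactivates C6; the carbonate then protects O-3 and O-5.
- Weak points: the silyl group on O-3 must be exchanged for the carbonate; chain extension then starts from a methyl ketone, where the C9=C10 bond forms as an isomer mixture; the enyne half is again left open.
- Comparison: at C5 this is the more secure method, and the intermolecular opening used in the chosen plan (step 12) is less certain. The chosen plan sets against it an opening of the same anti epoxide one stage earlier (21 to 22), which needs no protecting-group exchange and leaves C7 free to become an aldehyde that takes C8–C11 in one olefination with the C9 geometry carried by 24. A tethered opening from O-7 is held in reserve.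

Alternative 3: The cut is the triple bond C7'≡C8', made from a ketone. In the forward step the lithium reagent A7, which is lithiated trimethylsilyldiazomethane, adds to the carbonyl of the cross-conjugated dienone A6; silanolate elimination and extrusion of nitrogen leave an alkylidene carbene, and a 1,2-shift of an alkenyl group gives the enyne acetal A8.
- Merits: no terminal diyne, no aluminium alkyl and no palladium; 9'E is inherited from an aldol condensation that made A6; A8 is a protected C15 aldehyde that fits classical chain extension.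
- Weak points: the carbonyl of A6 lies between a tetrasubstituted ring alkene with a gem-dimethyl neighbour and an α-methyl enone, so addition of A7 is hindered and conjugate addition competes; alkylidene carbenes without an aryl group can insert into nearby C–H bonds (the ring C5' methyl is in 1,5 range) instead of rearranging; the product A8 stops at C15.
- Comparison: it is better at avoiding the unstable diyne 9 and the pyrophoric reagent 12. The chosen plan sets against it a stereospecific syn addition of a well-known reaction class, and the formation of the methyl branch, the 9'E alkene and the C10'–C11' bond in one flask, arriving directly at C20.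

Key step: step 6

Assumption (remark on the chemistry): the target is taken as the single (3S,5S,6S,3'R) diastereomer of the SMILES (C3–OH and C5–OH cis, C6–OH trans to both), and commercial 10 and 24 are used as their E isomers after removal of minor Z material.

## Route

Step 1
Reactants: 1 (4R,6R)-4-hydroxy-2,2,6-trimethylcyclohexanone (actinol)
Product: 2 (4R,6R)-4-(tert-butyldimethylsilyloxy)-2,2,6-trimethylcyclohexanone
Conditions: TBSCl, imidazole, DMF, rt
Reagents that add atoms: tert-butyldimethylsilyl chloride, CC(C)(C)[Si](C)(C)Cl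
Why: Imidazole-mediated silylation of the secondary alcohol; the ketone and both stereocentres are untouched.

Step 2
Reactants: 2 (4R,6R)-4-(tert-butyldimethylsilyloxy)-2,2,6-trimethylcyclohexanone
Product: 4 (4R)-4-(tert-butyldimethylsilyloxy)-2,6,6-trimethylcyclohex-1-en-1-yl trifluoromethanesulfonate, via lithium enolate 3 (not isolated)
Conditions: LiN(iPr)2, THF, −78 °C; PhNTf2, −78 °C → rt
Reagents that add atoms: N-phenylbis(trifluoromethanesulfonimide), O=S(=O)(N(c1ccccc1)S(=O)(=O)C(F)(F)F)C(F)(F)F
Why: The C6 methine is the only enolisable position, so a single tetrasubstituted enolate forms and is O-sulfonylated (enol triflate formation). The C6 stereocentre is erased on purpose and the silyloxy carbon is not affected.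

Step 3
Reactants: 5 1,4-bis(trimethylsilyl)buta-1,3-diyne; 4 (4R)-4-(tert-butyldimethylsilyloxy)-2,6,6-trimethylcyclohex-1-en-1-yl trifluoromethanesulfonate
Product: 8 tert-butyldimethyl{[(1R)-3,5,5-trimethyl-4-[4-(trimethylsilyl)buta-1,3-diyn-1-yl]cyclohex-3-en-1-yl]oxy}silane, via lithium (trimethylsilyl)butadiynide 6 (not isolated), via (trimethylsilyl)butadiynylzinc chloride 7 (not isolated)
Conditions: 5, MeLi·LiBr, THF/Et2O, rt; ZnCl2, 0 °C; 4, Pd(PPh3)4 (5 mol %), rt → 45 °C
Reagents that add atoms: none
Why: MeLi·LiBr cleaves one C–Si bond of 5, and after transmetalation to zinc a Negishi alkynylation of the enol triflate (oxidative addition to the zerovalent palladium complex, transmetalation, reductive elimination) forms C6'–C7'. The remaining silyl group keeps the diyne monofunctional and avoids isolating a volatile butadiyne.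

Step 4
Reactants: 8 tert-butyldimethyl{[(1R)-3,5,5-trimethyl-4-[4-(trimethylsilyl)buta-1,3-diyn-1-yl]cyclohex-3-en-1-yl]oxy}silane
Product: 9 {[(1R)-4-(buta-1,3-diyn-1-yl)-3,5,5-trimethylcyclohex-3-en-1-yl]oxy}(tert-butyl)dimethylsilane
Conditions: K2CO3 (cat.), MeOH/THF, 0 °C → rt; used at once as a solution
Reagents that add atoms: none
Why: Carbonate-catalysed methanolysis of the alkynyl C–Si bond (protodesilylation). The secondary silyl ether is stable to these conditions.

Step 5
Reactants: 10 ethyl (2E)-3-methyl-4-oxobut-2-enoate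
Product: 11 ethyl (2E,4E)-5-iodo-3-methylpenta-2,4-dienoate
Conditions: CrCl2, CHI3, THF/1,4-dioxane, 0 °C → rt
Reagents that add atoms: iodoform, IC(I)I
Why: Takai iodoolefination: the geminal dichromium carbenoid from CHI3 and CrCl2 adds to the aldehyde and eliminates to the E alkenyl iodide. The ester and the trisubstituted alkene are inert to this weakly basic reagent.

Step 6
Reactants: 9 {[(1R)-4-(buta-1,3-diyn-1-yl)-3,5,5-trimethylcyclohex-3-en-1-yl]oxy}(tert-butyl)dimethylsilane; 12 trimethylaluminium; 11 ethyl (2E,4E)-5-iodo-3-methylpenta-2,4-dienoate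
Product: 15 ethyl (2E,4E,6E)-9-[(4R)-4-(tert-butyldimethylsilyloxy)-2,6,6-trimethylcyclohex-1-en-1-yl]-3,7-dimethylnona-2,4,6-trien-8-ynoate, via alkenyldimethylalane 13 (not isolated), via alkenylzinc chloride 14 (not isolated)
Conditions: 12 (3 equiv), Cp2ZrCl2 (0.5 equiv), ClCH2CH2Cl, 0 °C → rt; volatiles removed in vacuo; THF, ZnCl2, 11, Pd(PPh3)4 (5 mol %), rt
Reagents that add atoms: none
Why: Cp2ZrCl2 and AlMe3 form a methylzirconocene–aluminate pair that adds methyl and metal syn across the terminal C≡C of 9, methyl to the internal carbon C9' and metal to C10', giving alane 13 after exchange to aluminium. ZnCl2 converts 13 into the alkenylzinc 14; oxidative addition of the C–I bond of 11 to the zerovalent palladium complex, transmetalation and reductive elimination then form C10'–C11' with retention at both alkenyl carbons. The closest known reaction type is the zirconium-catalysed methylalumination of terminal alkynes and conjugated enynes followed by palladium-catalysed Negishi alkenyl–alkenyl coupling. No ring is closed and no stereocentre is created; the stereochemical element is the 9'E geometry, which follows from syn addition because methyl and C10'–metal are cis and C8' is therefore trans to C11'. The step needs terminal over internal alkyne selectivity, which the substrate secures because the internal alkyne is shielded by the tetrasubstituted ring alkene and its gem-dimethyl neighbour. It also needs methyl on C9', which is the usual preference of the metal for the unhindered terminus. Removing excess AlMe3 before the coupling suppresses methyl transfer to 11, and the ester and silyl ether tolerate the alkenylzinc at rt.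

Step 7
Reactants: 15 ethyl (2E,4E,6E)-9-[(4R)-4-(tert-butyldimethylsilyloxy)-2,6,6-trimethylcyclohex-1-en-1-yl]-3,7-dimethylnona-2,4,6-trien-8-ynoate
Product: 16 (2E,4E,6E)-9-[(4R)-4-(tert-butyldimethylsilyloxy)-2,6,6-trimethylcyclohex-1-en-1-yl]-3,7-dimethylnona-2,4,6-trien-8-yn-1-ol
Conditions: iBu2AlH, CH2Cl2, −78 °C; aq. KNaC4H4O6 (potassium sodium tartrate)
Reagents that add atoms: none
Why: 1,2-Reduction of the conjugated ester to the allylic alcohol by the aluminium hydride. At low temperature the enyne, the polyene and the silyl ether are not touched.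

Step 8
Reactants: 16 (2E,4E,6E)-9-[(4R)-4-(tert-butyldimethylsilyloxy)-2,6,6-trimethylcyclohex-1-en-1-yl]-3,7-dimethylnona-2,4,6-trien-8-yn-1-ol
Product: 18 [(2E,4E,6E)-9-[(4R)-4-(tert-butyldimethylsilyloxy)-2,6,6-trimethylcyclohex-1-en-1-yl]-3,7-dimethylnona-2,4,6-trien-8-yn-1-yl]triphenylphosphonium bromide, via allylic bromide 17 (not isolated)
Conditions: PBr3, pyridine (cat.), Et2O, −20 °C; then PPh3, CH2Cl2, rt
Reagents that add atoms: phosphorus tribromide, BrP(Br)Br; triphenylphosphine, c1ccc(cc1)P(c1ccccc1)c1ccccc1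
Why: The primary allylic alcohol is converted to the bromide, and PPh3 then displaces bromide at the terminal carbon (SN2 quaternisation), as in retinyl phosphonium salts. Pyridine buffers HBr so that the silyl ether and the enyne survive.

Step 9
Reactants: 4 (4R)-4-(tert-butyldimethylsilyloxy)-2,6,6-trimethylcyclohex-1-en-1-yl trifluoromethanesulfonate
Product: 19 methyl (4R)-4-(tert-butyldimethylsilyloxy)-2,6,6-trimethylcyclohex-1-ene-1-carboxylate
Conditions: CO (1 atm), Pd(OAc)2 (5 mol %), PPh3, Et3N, MeOH/DMF, 60 °C
Reagents that add atoms: carbon monoxide, [C-]#[O+]; methanol, CO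
Why: Palladium-catalysed methoxycarbonylation of the enol triflate (oxidative addition, CO insertion, methanolysis of the acyl palladium) installs C7.

Step 10
Reactants: 19 methyl (4R)-4-(tert-butyldimethylsilyloxy)-2,6,6-trimethylcyclohex-1-ene-1-carboxylate
Product: 20 [(4R)-4-(tert-butyldimethylsilyloxy)-2,6,6-trimethylcyclohex-1-en-1-yl]methanol
Conditions: iBu2AlH, CH2Cl2, −78 °C → 0 °C; aq. KNaC4H4O6 (potassium sodium tartrate)
Reagents that add atoms: none
Why: Aluminium hydride reduction of the unsaturated ester to the allylic alcohol needed for directed epoxidation.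

Step 11
Reactants: 20 [(4R)-4-(tert-butyldimethylsilyloxy)-2,6,6-trimethylcyclohex-1-en-1-yl]methanol
Product: 21 [(1R,4S,6R)-4-(tert-butyldimethylsilyloxy)-2,2,6-trimethyl-7-oxabicyclo[4.1.0]heptan-1-yl]methanol (anti epoxide, oxirane oxygen trans to the silyloxy group)
Conditions: Ti(OiPr)4, D-(−)-diethyl tartrate, tBuOOH, CH2Cl2, −20 °C
Reagents that add atoms: tert-butyl hydroperoxide, CC(C)(C)OO
Why: Sharpless asymmetric epoxidation of the allylic alcohol. With D-(−)-tartrate the oxygen is delivered to the face of C5=C6 opposite the C3 silyloxy group, which is also the face peracids tend to prefer in this ring type, so reagent and substrate control should reinforce each other and set C5 and C6 together.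

Step 12
Reactants: 21 [(1R,4S,6R)-4-(tert-butyldimethylsilyloxy)-2,2,6-trimethyl-7-oxabicyclo[4.1.0]heptan-1-yl]methanol
Product: 22 (1S,2R,5S)-5-(tert-butyldimethylsilyloxy)-2-(hydroxymethyl)-1,3,3-trimethylcyclohexane-1,2-diol
Conditions: HClO4 (cat.), THF/H2O, 0 °C → rt
Reagents that add atoms: water, O
Why: Acid-catalysed hydrolysis of a 2,3-epoxy alcohol at the distal tertiary carbon: water attacks C5 with inversion (borderline SN2), so the new C5–OH is cis to the C3 oxygen and C6 keeps the oxirane oxygen. C6 is not attacked because it lies between the quaternary C1 and the hydroxymethyl carbon and is not allylic at this stage.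

Step 13
Reactants: 22 (1S,2R,5S)-5-(tert-butyldimethylsilyloxy)-2-(hydroxymethyl)-1,3,3-trimethylcyclohexane-1,2-diol
Product: 23 (1S,2S,4S)-4-(tert-butyldimethylsilyloxy)-1,2-dihydroxy-2,6,6-trimethylcyclohexane-1-carbaldehyde
Conditions: SO3·pyridine, DMSO, iPr2NEt, CH2Cl2, 0 °C; used without delay
Reagents that add atoms: none
Why: Parikh–Doering oxidation of the only oxidisable (primary) hydroxyl. The conditions are non-acidic and do not cleave the vicinal diol.

Step 14
Reactants: 23 (1S,2S,4S)-4-(tert-butyldimethylsilyloxy)-1,2-dihydroxy-2,6,6-trimethylcyclohexane-1-carbaldehyde; 24 ethyl (2E)-4-(diethoxyphosphoryl)-3-methylbut-2-enoate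
Product: 26 ethyl (2E,4E)-5-[(1S,2S,4S)-4-(tert-butyldimethylsilyloxy)-1,2-dihydroxy-2,6,6-trimethylcyclohexyl]-3-methylpenta-2,4-dienoate, via lithiated phosphonate 25 (not isolated)
Conditions: 24, LiN(SiMe3)2, THF/DMPU, −78 °C; then 23, −78 → 0 °C
Reagents that add atoms: none
Why: Horner–Wadsworth–Emmons olefination forms C7=C8 as the E alkene and brings in C9=C10 with its geometry. The stabilised phosphonate anion is too weakly basic to disturb the tertiary hydroxyls.

Step 15
Reactants: 26 ethyl (2E,4E)-5-[(1S,2S,4S)-4-(tert-butyldimethylsilyloxy)-1,2-dihydroxy-2,6,6-trimethylcyclohexyl]-3-methylpenta-2,4-dienoate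
Product: 27 (2E,4E)-5-[(1S,2S,4S)-4-(tert-butyldimethylsilyloxy)-1,2-dihydroxy-2,6,6-trimethylcyclohexyl]-3-methylpenta-2,4-dien-1-ol
Conditions: iBu2AlH (excess), CH2Cl2, −78 → −40 °C; aq. KNaC4H4O6 (potassium sodium tartrate)
Reagents that add atoms: none
Why: 1,2-Reduction of the dienoate. The free hydroxyls only consume hydride as aluminium alkoxides and are restored on neutral work-up.

Step 16
Reactants: 27 (2E,4E)-5-[(1S,2S,4S)-4-(tert-butyldimethylsilyloxy)-1,2-dihydroxy-2,6,6-trimethylcyclohexyl]-3-methylpenta-2,4-dien-1-ol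
Product: 28 (2E,4E)-5-[(1S,2S,4S)-4-(tert-butyldimethylsilyloxy)-1,2-dihydroxy-2,6,6-trimethylcyclohexyl]-3-methylpenta-2,4-dienal
Conditions: MnO2 (activated, excess), CH2Cl2, rt
Reagents that add atoms: none
Why: MnO2 oxidises only the primary allylic alcohol. The tertiary hydroxyls have no carbinol hydrogen.

Step 17
Reactants: 28 (2E,4E)-5-[(1S,2S,4S)-4-(tert-butyldimethylsilyloxy)-1,2-dihydroxy-2,6,6-trimethylcyclohexyl]-3-methylpenta-2,4-dienal; 24 ethyl (2E)-4-(diethoxyphosphoryl)-3-methylbut-2-enoate
Product: 30 ethyl (2E,4E,6E,8E)-9-[(1S,2S,4S)-4-(tert-butyldimethylsilyloxy)-1,2-dihydroxy-2,6,6-trimethylcyclohexyl]-3,7-dimethylnona-2,4,6,8-tetraenoate, via sodium phosphonate salt 29 (not isolated)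
Conditions: 24, NaN(SiMe3)2, THF, −78 °C; then 28, −78 → 0 °C
Reagents that add atoms: none
Why: A second Horner–Wadsworth–Emmons olefination forms C11=C12 (E) and brings in C13=C14; the sodium salt 29 is reactive enough towards the unhindered conjugated dienal without a polar cosolvent, and addition to such an aldehyde is reversible enough for the E alkene to dominate. Minor geometric isomers are removed at this ester stage.

Step 18
Reactants: 30 ethyl (2E,4E,6E,8E)-9-[(1S,2S,4S)-4-(tert-butyldimethylsilyloxy)-1,2-dihydroxy-2,6,6-trimethylcyclohexyl]-3,7-dimethylnona-2,4,6,8-tetraenoate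
Product: 31 (2E,4E,6E,8E)-9-[(1S,2S,4S)-4-(tert-butyldimethylsilyloxy)-1,2-dihydroxy-2,6,6-trimethylcyclohexyl]-3,7-dimethylnona-2,4,6,8-tetraen-1-ol
Conditions: iBu2AlH (excess), CH2Cl2, −78 → −40 °C; aq. KNaC4H4O6 (potassium sodium tartrate)
Reagents that add atoms: none
Why: Aluminium hydride 1,2-reduction of the tetraenoate, as in step 15.

Step 19
Reactants: 31 (2E,4E,6E,8E)-9-[(1S,2S,4S)-4-(tert-butyldimethylsilyloxy)-1,2-dihydroxy-2,6,6-trimethylcyclohexyl]-3,7-dimethylnona-2,4,6,8-tetraen-1-ol
Product: 32 (2E,4E,6E,8E)-9-[(1S,2S,4S)-4-(tert-butyldimethylsilyloxy)-1,2-dihydroxy-2,6,6-trimethylcyclohexyl]-3,7-dimethylnona-2,4,6,8-tetraenal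
Conditions: MnO2 (activated, excess), CH2Cl2, rt, dark
Reagents that add atoms: none
Why: Chemoselective MnO2 oxidation of the primary allylic alcohol to the retinal-type aldehyde under neutral conditions that spare the tertiary allylic C6–OH.

Step 20
Reactants: 18 [(2E,4E,6E)-9-[(4R)-4-(tert-butyldimethylsilyloxy)-2,6,6-trimethylcyclohex-1-en-1-yl]-3,7-dimethylnona-2,4,6-trien-8-yn-1-yl]triphenylphosphonium bromide; 32 (2E,4E,6E,8E)-9-[(1S,2S,4S)-4-(tert-butyldimethylsilyloxy)-1,2-dihydroxy-2,6,6-trimethylcyclohexyl]-3,7-dimethylnona-2,4,6,8-tetraenal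
Product: 35 (3S,5S,6S,3'R)-3,3'-bis-O-(tert-butyldimethylsilyl)-7',8'-didehydro-5,6-dihydro-β,β-carotene-3,5,6,3'-tetrol (all-E), via phosphorus ylide 33 (not isolated), via 15Z isomer 34 (not isolated)
Conditions: NaOMe, CH2Cl2/MeOH, 0 °C → rt, argon, dark; then EtOAc/heptane, 70 °C
Reagents that add atoms: none
Why: Wittig reaction of the semistabilised C20 ylide with the C20 polyenal forms C15=C15' as an E/Z mixture. Gentle heating without iodine should convert the central Z bond to E, which is the lowest isomerisation barrier in the chain, and leave the mechanistically set 9'E enyne alone.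

Step 21
Reactants: 35 (3S,5S,6S,3'R)-3,3'-bis-O-(tert-butyldimethylsilyl)-7',8'-didehydro-5,6-dihydro-β,β-carotene-3,5,6,3'-tetrol
Product: 36 (3S,5S,6S,3'R)-7',8'-didehydro-5,6-dihydro-β,β-carotene-3,5,6,3'-tetrol
Conditions: Bu4NF, THF, rt, argon, dark
Reagents that add atoms: none
Why: Fluoride cleavage of both secondary silyl ethers under non-acidic conditions, so the tertiary allylic C6–OH and the polyene are not put at risk.

## Compound list

1 | (4R,6R)-4-hydroxy-2,2,6-trimethylcyclohexanone (actinol) | O=C1C(C)(C)C[C@H](O)C[C@H]1C | starting material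
2 | (4R,6R)-4-(tert-butyldimethylsilyloxy)-2,2,6-trimethylcyclohexanone | O=C1C(C)(C)C[C@H](O[Si](C)(C)C(C)(C)C)C[C@H]1C | intermediate
3 | lithium (4R)-4-(tert-butyldimethylsilyloxy)-2,6,6-trimethylcyclohex-1-en-1-olate | CC1=C(O[Li])C(C)(C)C[C@H](O[Si](C)(C)C(C)(C)C)C1 | intermediate (not isolated)
4 | (4R)-4-(tert-butyldimethylsilyloxy)-2,6,6-trimethylcyclohex-1-en-1-yl trifluoromethanesulfonate | CC1=C(OS(=O)(=O)C(F)(F)F)C(C)(C)C[C@H](O[Si](C)(C)C(C)(C)C)C1 | intermediate
5 | 1,4-bis(trimethylsilyl)buta-1,3-diyne | C[Si](C)(C)C#CC#C[Si](C)(C)C | starting material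
6 | lithium 4-(trimethylsilyl)buta-1,3-diyn-1-ide | [Li]C#CC#C[Si](C)(C)C | intermediate (not isolated)
7 | chloro[4-(trimethylsilyl)buta-1,3-diyn-1-yl]zinc | Cl[Zn]C#CC#C[Si](C)(C)C | intermediate (not isolated)
8 | tert-butyldimethyl{[(1R)-3,5,5-trimethyl-4-[4-(trimethylsilyl)buta-1,3-diyn-1-yl]cyclohex-3-en-1-yl]oxy}silane | CC1=C(C#CC#C[Si](C)(C)C)C(C)(C)C[C@H](O[Si](C)(C)C(C)(C)C)C1 | intermediate
9 | {[(1R)-4-(buta-1,3-diyn-1-yl)-3,5,5-trimethylcyclohex-3-en-1-yl]oxy}(tert-butyl)dimethylsilane | CC1=C(C#CC#C)C(C)(C)C[C@H](O[Si](C)(C)C(C)(C)C)C1 | intermediate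
10 | ethyl (2E)-3-methyl-4-oxobut-2-enoate | CCOC(=O)/C=C(C)/C=O | starting material
11 | ethyl (2E,4E)-5-iodo-3-methylpenta-2,4-dienoate | CCOC(=O)/C=C(C)/C=C/I | intermediate
12 | trimethylaluminium | C[Al](C)C | starting material
13 | {(1E)-4-[(4R)-4-(tert-butyldimethylsilyloxy)-2,6,6-trimethylcyclohex-1-en-1-yl]-2-methylbut-1-en-3-yn-1-yl}dimethylalane | CC1=C(C#C/C(C)=C/[Al](C)C)C(C)(C)C[C@H](O[Si](C)(C)C(C)(C)C)C1 | intermediate (not isolated)
14 | chloro{(1E)-4-[(4R)-4-(tert-butyldimethylsilyloxy)-2,6,6-trimethylcyclohex-1-en-1-yl]-2-methylbut-1-en-3-yn-1-yl}zinc | CC1=C(C#C/C(C)=C/[Zn]Cl)C(C)(C)C[C@H](O[Si](C)(C)C(C)(C)C)C1 | intermediate (not isolated)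
15 | ethyl (2E,4E,6E)-9-[(4R)-4-(tert-butyldimethylsilyloxy)-2,6,6-trimethylcyclohex-1-en-1-yl]-3,7-dimethylnona-2,4,6-trien-8-ynoate | CC1=C(C#C/C(C)=C/C=C/C(C)=C/C(=O)OCC)C(C)(C)C[C@H](O[Si](C)(C)C(C)(C)C)C1 | intermediate
16 | (2E,4E,6E)-9-[(4R)-4-(tert-butyldimethylsilyloxy)-2,6,6-trimethylcyclohex-1-en-1-yl]-3,7-dimethylnona-2,4,6-trien-8-yn-1-ol | CC1=C(C#C/C(C)=C/C=C/C(C)=C/CO)C(C)(C)C[C@H](O[Si](C)(C)C(C)(C)C)C1 | intermediate
17 | {[(1R)-4-[(3E,5E,7E)-9-bromo-3,7-dimethylnona-3,5,7-trien-1-yn-1-yl]-3,5,5-trimethylcyclohex-3-en-1-yl]oxy}(tert-butyl)dimethylsilane | CC1=C(C#C/C(C)=C/C=C/C(C)=C/CBr)C(C)(C)C[C@H](O[Si](C)(C)C(C)(C)C)C1 | intermediate (not isolated)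
18 | [(2E,4E,6E)-9-[(4R)-4-(tert-butyldimethylsilyloxy)-2,6,6-trimethylcyclohex-1-en-1-yl]-3,7-dimethylnona-2,4,6-trien-8-yn-1-yl]triphenylphosphonium bromide | CC1=C(C#C/C(C)=C/C=C/C(C)=C/C[P+](c2ccccc2)(c2ccccc2)c2ccccc2)C(C)(C)C[C@H](O[Si](C)(C)C(C)(C)C)C1.[Br-] | intermediate
19 | methyl (4R)-4-(tert-butyldimethylsilyloxy)-2,6,6-trimethylcyclohex-1-ene-1-carboxylate | CC1=C(C(=O)OC)C(C)(C)C[C@H](O[Si](C)(C)C(C)(C)C)C1 | intermediate
20 | [(4R)-4-(tert-butyldimethylsilyloxy)-2,6,6-trimethylcyclohex-1-en-1-yl]methanol | CC1=C(CO)C(C)(C)C[C@H](O[Si](C)(C)C(C)(C)C)C1 | intermediate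
21 | [(1R,4S,6R)-4-(tert-butyldimethylsilyloxy)-2,2,6-trimethyl-7-oxabicyclo[4.1.0]heptan-1-yl]methanol | OC[C@]12C(C)(C)C[C@H](O[Si](C)(C)C(C)(C)C)C[C@@]1(C)O2 | intermediate
22 | (1S,2R,5S)-5-(tert-butyldimethylsilyloxy)-2-(hydroxymethyl)-1,3,3-trimethylcyclohexane-1,2-diol | OC[C@]1(O)C(C)(C)C[C@H](O[Si](C)(C)C(C)(C)C)C[C@]1(C)O | intermediate
23 | (1S,2S,4S)-4-(tert-butyldimethylsilyloxy)-1,2-dihydroxy-2,6,6-trimethylcyclohexane-1-carbaldehyde | O=C[C@]1(O)C(C)(C)C[C@H](O[Si](C)(C)C(C)(C)C)C[C@]1(C)O | intermediate
24 | ethyl (2E)-4-(diethoxyphosphoryl)-3-methylbut-2-enoate | CCOC(=O)/C=C(C)/CP(=O)(OCC)OCC | starting material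
25 | lithium salt of ethyl (2E)-4-(diethoxyphosphoryl)-3-methylbut-2-enoate (C4 carbanion) | CCOC(=O)/C=C(C)/[CH-]P(=O)(OCC)OCC.[Li+] | intermediate (not isolated)
26 | ethyl (2E,4E)-5-[(1S,2S,4S)-4-(tert-butyldimethylsilyloxy)-1,2-dihydroxy-2,6,6-trimethylcyclohexyl]-3-methylpenta-2,4-dienoate | CCOC(=O)/C=C(C)/C=C/[C@]1(O)C(C)(C)C[C@H](O[Si](C)(C)C(C)(C)C)C[C@]1(C)O | intermediate
27 | (2E,4E)-5-[(1S,2S,4S)-4-(tert-butyldimethylsilyloxy)-1,2-dihydroxy-2,6,6-trimethylcyclohexyl]-3-methylpenta-2,4-dien-1-ol | OC/C=C(C)/C=C/[C@]1(O)C(C)(C)C[C@H](O[Si](C)(C)C(C)(C)C)C[C@]1(C)O | intermediate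
28 | (2E,4E)-5-[(1S,2S,4S)-4-(tert-butyldimethylsilyloxy)-1,2-dihydroxy-2,6,6-trimethylcyclohexyl]-3-methylpenta-2,4-dienal | O=C/C=C(C)/C=C/[C@]1(O)C(C)(C)C[C@H](O[Si](C)(C)C(C)(C)C)C[C@]1(C)O | intermediate
29 | sodium salt of ethyl (2E)-4-(diethoxyphosphoryl)-3-methylbut-2-enoate (C4 carbanion) | CCOC(=O)/C=C(C)/[CH-]P(=O)(OCC)OCC.[Na+] | intermediate (not isolated)
30 | ethyl (2E,4E,6E,8E)-9-[(1S,2S,4S)-4-(tert-butyldimethylsilyloxy)-1,2-dihydroxy-2,6,6-trimethylcyclohexyl]-3,7-dimethylnona-2,4,6,8-tetraenoate | CCOC(=O)/C=C(C)/C=C/C=C(C)/C=C/[C@]1(O)C(C)(C)C[C@H](O[Si](C)(C)C(C)(C)C)C[C@]1(C)O | intermediate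
31 | (2E,4E,6E,8E)-9-[(1S,2S,4S)-4-(tert-butyldimethylsilyloxy)-1,2-dihydroxy-2,6,6-trimethylcyclohexyl]-3,7-dimethylnona-2,4,6,8-tetraen-1-ol | OC/C=C(C)/C=C/C=C(C)/C=C/[C@]1(O)C(C)(C)C[C@H](O[Si](C)(C)C(C)(C)C)C[C@]1(C)O | intermediate
32 | (2E,4E,6E,8E)-9-[(1S,2S,4S)-4-(tert-butyldimethylsilyloxy)-1,2-dihydroxy-2,6,6-trimethylcyclohexyl]-3,7-dimethylnona-2,4,6,8-tetraenal | O=C/C=C(C)/C=C/C=C(C)/C=C/[C@]1(O)C(C)(C)C[C@H](O[Si](C)(C)C(C)(C)C)C[C@]1(C)O | intermediate
33 | ylide of 18: [(2E,4E,6E)-9-[(4R)-4-(tert-butyldimethylsilyloxy)-2,6,6-trimethylcyclohex-1-en-1-yl]-3,7-dimethylnona-2,4,6-trien-8-yn-1-ylidene]triphenylphosphorane | CC1=C(C#C/C(C)=C/C=C/C(C)=C/C=P(c2ccccc2)(c2ccccc2)c2ccccc2)C(C)(C)C[C@H](O[Si](C)(C)C(C)(C)C)C1 | intermediate (not isolated)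
34 | (15Z)-isomer of 35: (3S,5S,6S,3'R,15Z)-3,3'-bis-O-(tert-butyldimethylsilyl)-7',8'-didehydro-5,6-dihydro-β,β-carotene-3,5,6,3'-tetrol | CC1=C(C#C/C(C)=C/C=C/C(C)=C/C=C\C=C(C)\C=C\C=C(C)\C=C\[C@]2(O)C(C)(C)C[C@H](O[Si](C)(C)C(C)(C)C)C[C@]2(C)O)C(C)(C)C[C@H](O[Si](C)(C)C(C)(C)C)C1 | intermediate (not isolated)
35 | (3S,5S,6S,3'R)-3,3'-bis-O-(tert-butyldimethylsilyl)-7',8'-didehydro-5,6-dihydro-β,β-carotene-3,5,6,3'-tetrol (all-E) | CC1=C(C#C/C(C)=C/C=C/C(C)=C/C=C/C=C(C)/C=C/C=C(C)/C=C/[C@]2(O)C(C)(C)C[C@H](O[Si](C)(C)C(C)(C)C)C[C@]2(C)O)C(C)(C)C[C@H](O[Si](C)(C)C(C)(C)C)C1 | intermediate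
36 | (3S,5S,6S,3'R)-7',8'-didehydro-5,6-dihydro-β,β-carotene-3,5,6,3'-tetrol (all-E) | CC1=C(C#C/C(C)=C/C=C/C(C)=C/C=C/C=C(C)/C=C/C=C(C)/C=C/[C@]2(O)C(C)(C)C[C@H](O)C[C@]2(C)O)C(C)(C)C[C@H](O)C1 | target

## Step count and risks

Total: 21 steps. Longest linear sequence: 15 steps (steps 1, 2, 9–19, 20, 21). The ring B branch takes steps 1–4 and 6–8, and iodide 11 takes one step.

**Step 6 (key step).** The most likely failure is metalation of the acidic terminal C–H of the conjugated diyne by the aluminium reagent in competition with carbometalation. Further carbometalation of the enyne product, methyl transfer from residual aluminium during the coupling, and isomerisation of the conjugated alkenyl metal are also possible. In the fallback the C9'=C10' alkene is bought instead of made. It sets out from triflate 4: Sonogashira coupling with commercial (E)-3-methylpent-2-en-4-yn-1-ol (Pd(PPh3)4, CuI, iPr2NH) should give the C15 enynol F1, MnO2 oxidation the enynal F2, and Horner–Wadsworth–Emmons reaction with the lithium salt 25 of phosphonate 24 comes back to the route at ester 15.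

**Step 12.** The axial approach of water to C5 runs between the axial C1 methyl and the C3 silyloxy group. Loss of a proton from the developing tertiary cation (allylic alcohols), semipinacol ring contraction, partial retention at C5, or acid cleavage of the silyl ether before the oxirane opens may therefore compete with hydrolysis. The fallback delivers the oxygen intramolecularly from O-7. It sets out from epoxy alcohol 21: acylation with di-tert-butyl dicarbonate (DMAP) gives the tert-butyl carbonate F3, BF3·OEt2 at −78 °C closes the six-membered 5,7-cyclic carbonate F4 by attack of the carbonyl oxygen on C5 with inversion, and K2CO3 in methanol releases triol 22, where the route is rejoined.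

**Step 14 (with the aldehyde made in step 13).** The α-hydroxy aldehyde may undergo base-induced acyloin-type ring expansion, or olefination at the neopentyl formyl group may be slow under the basic conditions. The fallback uses a neutral ylide and a two-stage chain build. It sets out from aldehyde 23: Wittig reaction with Ph3P=CHC(O)CH3 in warm toluene gives enone F5, Horner–Wadsworth–Emmons reaction with diethyl cyanomethylphosphonate (NaH, THF) gives nitrile F6 after removal of the 9Z isomer, and iBu2AlH reduction with mild hydrolysis of the imine comes back at aldehyde 28.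

**Step 3.** Oxidative homocoupling or oligomerisation of the diynyl metal may outrun the slow oxidative addition of the hindered tetrasubstituted triflate. The fallback assembles the diyne as C2 + C2. It sets out from triflate 4: Sonogashira coupling with trimethylsilylacetylene gives F7, K2CO3 in methanol gives the terminal enyne F8, Cadiot–Chodkiewicz coupling with (bromoethynyl)triethylsilane (CuCl, NH2OH·HCl, BuNH2) gives the triethylsilyl diyne F9, and K2CO3 in methanol comes back at diyne 9.

**Step 20.** Low E selectivity at C15=C15' would force longer heating, with geometric drift at the 9' enyne bond, and the polyenal may degrade under methoxide. The fallback is a phosphonate olefination. It sets out from alcohol 16 through bromide 17: Michaelis–Becker reaction with NaP(O)(OEt)2 gives phosphonate F10, and its potassium salt (KOtBu, THF) with aldehyde 32 should give 35 directly with high E selectivity, where the route is rejoined.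

## Further compounds

F1 | step 6 | (2E)-5-[(4R)-4-(tert-butyldimethylsilyloxy)-2,6,6-trimethylcyclohex-1-en-1-yl]-3-methylpent-2-en-4-yn-1-ol | CC1=C(C#C/C(C)=C/CO)C(C)(C)C[C@H](O[Si](C)(C)C(C)(C)C)C1
F2 | step 6 | (2E)-5-[(4R)-4-(tert-butyldimethylsilyloxy)-2,6,6-trimethylcyclohex-1-en-1-yl]-3-methylpent-2-en-4-ynal | CC1=C(C#C/C(C)=C/C=O)C(C)(C)C[C@H](O[Si](C)(C)C(C)(C)C)C1
F3 | step 12 | tert-butyl [(1R,4S,6R)-4-(tert-butyldimethylsilyloxy)-2,2,6-trimethyl-7-oxabicyclo[4.1.0]heptan-1-yl]methyl carbonate | CC(C)(C)OC(=O)OC[C@]12C(C)(C)C[C@H](O[Si](C)(C)C(C)(C)C)C[C@@]1(C)O2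
F4 | step 12 | 5,7-cyclic carbonate of triol 22 (six-membered carbonate across O-5 and O-7, C6–OH free, cis ring fusion) | O=C1OC[C@]2(O)C(C)(C)C[C@H](O[Si](C)(C)C(C)(C)C)C[C@]2(C)O1
F5 | step 14 | (3E)-4-[(1S,2S,4S)-4-(tert-butyldimethylsilyloxy)-1,2-dihydroxy-2,6,6-trimethylcyclohexyl]but-3-en-2-one | CC(=O)/C=C/[C@]1(O)C(C)(C)C[C@H](O[Si](C)(C)C(C)(C)C)C[C@]1(C)O
F6 | step 14 | (2E,4E)-5-[(1S,2S,4S)-4-(tert-butyldimethylsilyloxy)-1,2-dihydroxy-2,6,6-trimethylcyclohexyl]-3-methylpenta-2,4-dienenitrile | N#C/C=C(C)/C=C/[C@]1(O)C(C)(C)C[C@H](O[Si](C)(C)C(C)(C)C)C[C@]1(C)O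
F7 | step 3 | tert-butyldimethyl{[(1R)-3,5,5-trimethyl-4-[(trimethylsilyl)ethynyl]cyclohex-3-en-1-yl]oxy}silane | CC1=C(C#C[Si](C)(C)C)C(C)(C)C[C@H](O[Si](C)(C)C(C)(C)C)C1
F8 | step 3 | tert-butyl{[(1R)-4-ethynyl-3,5,5-trimethylcyclohex-3-en-1-yl]oxy}dimethylsilane | CC1=C(C#C)C(C)(C)C[C@H](O[Si](C)(C)C(C)(C)C)C1
F9 | step 3 | tert-butyldimethyl{[(1R)-3,5,5-trimethyl-4-[4-(triethylsilyl)buta-1,3-diyn-1-yl]cyclohex-3-en-1-yl]oxy}silane | CC1=C(C#CC#C[Si](CC)(CC)CC)C(C)(C)C[C@H](O[Si](C)(C)C(C)(C)C)C1
F10 | step 20 | diethyl [(2E,4E,6E)-9-[(4R)-4-(tert-butyldimethylsilyloxy)-2,6,6-trimethylcyclohex-1-en-1-yl]-3,7-dimethylnona-2,4,6-trien-8-yn-1-yl]phosphonate | CC1=C(C#C/C(C)=C/C=C/C(C)=C/CP(=O)(OCC)OCC)C(C)(C)C[C@H](O[Si](C)(C)C(C)(C)C)C1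
A1 | alternative 1 | 3-hydroxy-4-methyl-2H-pyran-2-one | CC1=C(O)C(=O)OC=C1
A2 | alternative 1 | methacrolein (2-methylprop-2-enal) | CC(=C)C=O
A3 | alternative 1 | 4-hydroxy-5,8-dimethyl-3-oxo-2-oxabicyclo[2.2.2]oct-5-ene-8-carbaldehyde | O=C1O[C@@H]2C=C(C)[C@@]1(O)C(C)(C=O)C2
A4 | alternative 2 | tert-butyl carbonate of (3S,5R,6S)-5,6-epoxy-3-hydroxy-5,6-dihydro-β-ionone | CC(=O)/C=C/[C@]12C(C)(C)C[C@H](OC(=O)OC(C)(C)C)C[C@@]1(C)O2
A5 | alternative 2 | 3,5-cyclic carbonate of (3S,5S,6S)-3,5,6-trihydroxy-5,6-dihydro-β-ionone | CC(=O)/C=C/[C@]1(O)C(C)(C)C[C@H]2C[C@]1(C)OC(=O)O2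
A6 | alternative 3 | (2E)-1-[(4R)-4-(tert-butyldimethylsilyloxy)-2,6,6-trimethylcyclohex-1-en-1-yl]-4,4-diethoxy-2-methylbut-2-en-1-one | CC1=C(C(=O)/C(C)=C/C(OCC)OCC)C(C)(C)C[C@H](O[Si](C)(C)C(C)(C)C)C1
A7 | alternative 3 | lithiated trimethylsilyldiazomethane | [Li]C(=[N+]=[N-])[Si](C)(C)C
A8 | alternative 3 | diethyl acetal of (2E)-5-[(4R)-4-(tert-butyldimethylsilyloxy)-2,6,6-trimethylcyclohex-1-en-1-yl]-3-methylpent-2-en-4-ynal | CC1=C(C#C/C(C)=C/C(OCC)OCC)C(C)(C)C[C@H](O[Si](C)(C)C(C)(C)C)C1
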